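**Plan**

- Numbering: chroman part O1, C2(CH3)2, C3, C4, C4a, C5(OMe), C6, C7, C8, C8a; coumarin part as usual. The retrosynthesis first cuts the coumarin pyranone ring (C3=C4 and the lactone O1–C2 bond, a Perkin–Oglialoro condensation), then the C6–CH2 bond of the resulting (chroman-6-yl)acetic acid (malonate arylation of a C6 chloride).
- Last, the dihydropyran ring of the chroman is cut at C3–C2 and at O1–C8a at once, which releases acetone and a 2-fluorostyrene.
- Enabling feature: O1–C2(CH3)2 is an intact acetone unit, and C4–C3 is a vinyl group on C4a whose terminal carbon accepts the acetone ketyl. C8a lies ortho to that chain, para to C6 and meta to C5–OMe, so fluorine on C8a and chlorine on C6 make C8a a site for SNAr by the new tertiary alkoxide; the same chlorine later carries the coumarin.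
- Forward order: the tetrasubstituted benzene ring is set by lithiation between F and OMe, formylation and methylenation; the pyran ring of the chroman is then closed; the arylacetic acid is installed; the coumarin pyranone ring is closed last, followed by deacetylation.
- Stereochemistry: the target has no stereocentre and no stereogenic double bond, so nothing has to be controlled.

Key step: step 3

Remark: compounds 1, 5, 8 and 12 are taken as purchasable. The fluorine and chlorine atoms are helper groups that are both consumed on the way (F in step 3, Cl in step 4).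

**Step 1**
Reactants: 1 2-chloro-5-fluoroanisole
Product: 3 3-chloro-6-fluoro-2-methoxybenzaldehyde, via aryllithium 2 (not isolated)
Conditions: LiN(i-Pr)2, THF, −78 °C; DMF, −78 to 0 °C; aq. HCl
Reagents that add atoms: N,N-dimethylformamide, CN(C)C=O
Why: Directed ortho-lithiation should remove the ring proton flanked by F and OMe, the most acidic one, without touching the C–Cl bond, and the aryllithium is formylated by DMF below the temperature at which LiF would be lost.

**Step 2**
Reactants: 3 3-chloro-6-fluoro-2-methoxybenzaldehyde
Product: 4 1-chloro-4-fluoro-2-methoxy-3-vinylbenzene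
Conditions: Ph3PCH3Br, KOt-Bu, THF, 0 °C to rt
Reagents that add atoms: methyltriphenylphosphonium bromide, C[P+](c1ccccc1)(c1ccccc1)c1ccccc1.[Br-]
Why: Wittig methylenation of an aromatic aldehyde with the non-stabilised ylide is fast at 0 °C and should outrun any attack of base on the fluorine ortho to the formyl group.

**Step 3**
Reactants: 4 1-chloro-4-fluoro-2-methoxy-3-vinylbenzene; 5 acetone (in excess)
Product: 7 6-chloro-5-methoxy-2,2-dimethylchroman, via carbinol 6 (not isolated)
Conditions: SmI2, HMPA, t-BuOH, THF, 0 °C to rt; then THF and excess acetone distilled off, KOt-Bu, 65 °C in the remaining HMPA, same flask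
Reagents that add atoms: none
Why: Divalent samarium with HMPA should reduce acetone to its ketyl, a nucleophilic radical that adds to the terminal vinyl carbon of 4 (C3–C2 bond) because only this regiochemistry gives a benzylic radical; a second electron transfer and protonation by t-BuOH leave the trivalent samarium alkoxide of carbinol 6. KOt-Bu then frees the tertiary alkoxide, which attacks the C–F carbon ortho to the side chain and expels fluoride through a Meisenheimer adduct (O1–C8a bond). The closest known reaction types are the SmI2–HMPA ketyl–olefin coupling of ketones with styrenes and the intramolecular SNAr of 3-(2-fluorophenyl)propoxides to chromans, here run one after the other in one flask. The pyran ring closes in the 6-exo-trig mode (addition step of the SNAr), helped by the gem-dimethyl group. No stereocentre is formed. The step needs the benzylic-radical regiochemistry in the C–C bond formation and substitution of F in preference to Cl or OMe; the latter is secured by fluoride being the best leaving group in SNAr, by the six-membered transition state that reaches only the ortho carbon, and by the para chlorine and meta methoxy group that stabilise the anionic adduct.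

**Step 4**
Reactants: 7 6-chloro-5-methoxy-2,2-dimethylchroman; 8 diethyl malonate
Product: 9 diethyl 2-(5-methoxy-2,2-dimethylchroman-6-yl)malonate
Conditions: Pd(dba)2 (cat.), P(t-Bu)3 (cat.), K3PO4, toluene, 80 °C
Reagents that add atoms: none
Why: Palladium-catalysed α-arylation of a malonate: the bulky electron-rich phosphine should let zerovalent palladium insert into the electron-rich aryl chloride, and the stabilised enolate gives only monoarylation under the mild phosphate base.

**Step 5**
Reactants: 9 diethyl 2-(5-methoxy-2,2-dimethylchroman-6-yl)malonate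
Product: 11 2-(5-methoxy-2,2-dimethylchroman-6-yl)acetic acid, via malonic acid 10 (not isolated)
Conditions: KOH, EtOH/H2O, reflux; then aq. HCl to pH 1, 80 °C
Reagents that add atoms: potassium hydroxide (hydroxide oxygen), [K+].[OH-]
Why: Saponification followed by thermal decarboxylation of the arylmalonic acid (malonic ester synthesis) should give the arylacetic acid, and the chroman ether and the aryl methyl ether are inert to both media.

**Step 6**
Reactants: 11 2-(5-methoxy-2,2-dimethylchroman-6-yl)acetic acid; 12 2,4-dihydroxy-6-methoxybenzaldehyde
Product: 13 5-methoxy-3-(5-methoxy-2,2-dimethylchroman-6-yl)-2-oxo-2H-chromen-7-yl acetate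
Conditions: Ac2O, Et3N, 120 °C
Reagents that add atoms: acetic anhydride, CC(=O)OC(C)=O
Why: Perkin–Oglialoro condensation: the mixed anhydride of 11 is enolised by Et3N, condenses with the aldehyde carbon (the future C4) and lactonises through the ortho oxygen to the 3-arylcoumarin, while the para hydroxyl ends as the acetate.

**Step 7**
Reactants: 13 5-methoxy-3-(5-methoxy-2,2-dimethylchroman-6-yl)-2-oxo-2H-chromen-7-yl acetate
Product: 14 7-hydroxy-5-methoxy-3-(5-methoxy-2,2-dimethylchroman-6-yl)-2H-chromen-2-one
Conditions: HCl (cat.), MeOH, 60 °C
Reagents that add atoms: none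
Why: Acid-catalysed methanolysis (transesterification) should remove the phenolic acetate, while the coumarin lactone, the chroman ether and both methyl ethers are stable to dilute methanolic HCl.

**Compound list**

1 | 2-chloro-5-fluoroanisole (1-chloro-4-fluoro-2-methoxybenzene) | COc1cc(F)ccc1Cl | starting material
2 | (3-chloro-6-fluoro-2-methoxyphenyl)lithium | COc1c(Cl)ccc(F)c1[Li] | intermediate
3 | 3-chloro-6-fluoro-2-methoxybenzaldehyde | COc1c(Cl)ccc(F)c1C=O | intermediate
4 | 1-chloro-4-fluoro-2-methoxy-3-vinylbenzene | COc1c(Cl)ccc(F)c1C=C | intermediate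
5 | acetone | CC(C)=O | starting material
6 | 4-(3-chloro-6-fluoro-2-methoxyphenyl)-2-methylbutan-2-ol | COc1c(Cl)ccc(F)c1CCC(C)(C)O | intermediate
7 | 6-chloro-5-methoxy-2,2-dimethylchroman | COc1c(Cl)ccc2c1CCC(C)(C)O2 | intermediate
8 | diethyl malonate | CCOC(=O)CC(=O)OCC | starting material
9 | diethyl 2-(5-methoxy-2,2-dimethylchroman-6-yl)malonate | CCOC(=O)C(C(=O)OCC)c1ccc2c(c1OC)CCC(C)(C)O2 | intermediate
10 | 2-(5-methoxy-2,2-dimethylchroman-6-yl)malonic acid | OC(=O)C(C(=O)O)c1ccc2c(c1OC)CCC(C)(C)O2 | intermediate
11 | 2-(5-methoxy-2,2-dimethylchroman-6-yl)acetic acid | OC(=O)Cc1ccc2c(c1OC)CCC(C)(C)O2 | intermediate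
12 | 2,4-dihydroxy-6-methoxybenzaldehyde | COc1cc(O)cc(O)c1C=O | starting material
13 | 5-methoxy-3-(5-methoxy-2,2-dimethylchroman-6-yl)-2-oxo-2H-chromen-7-yl acetate | COc1c(-c2cc3c(OC)cc(OC(C)=O)cc3oc2=O)ccc2c1CCC(C)(C)O2 | intermediate
14 | 7-hydroxy-5-methoxy-3-(5-methoxy-2,2-dimethylchroman-6-yl)-2H-chromen-2-one | COc1c(-c2cc3c(OC)cc(O)cc3oc2=O)ccc2c1CCC(C)(C)O2 | target

**Step count and risks**

Total step count: 7. Longest linear sequence: 7 steps (1 to 14).

Steps most likely to fail:

Step 3. The ketyl may be used up by pinacol coupling and over-reduction faster than it adds to the twisted, electron-rich styrene, and the trivalent samarium salts may hold the alkoxide so firmly that ring closure stalls at the carbinol. The fallback builds the carbinol by polar chemistry and sets out from aldehyde 3. Wittig olefination with 1-(triphenylphosphoranylidene)propan-2-one (toluene, 90 °C) should give (E)-4-(3-chloro-6-fluoro-2-methoxyphenyl)but-3-en-2-one F1. Hydrogenation of the C=C bond over RhCl(PPh3)3, which leaves the aryl chloride alone, should give 4-(3-chloro-6-fluoro-2-methoxyphenyl)butan-2-one F2. MeMgBr (THF, 0 °C) then gives carbinol 6, this time isolated, and NaH in DMF at 90 °C closes it by SNAr; the fallback comes back to the route at 7.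

Step 4. Reductive elimination from the hindered arylpalladium malonate (ortho methoxy group) may be slower than protodehalogenation of the electron-rich chloride. The fallback replaces the enolate by a small vinyl partner and sets out from 7. Suzuki–Miyaura coupling with potassium vinyltrifluoroborate (Pd(OAc)2, XPhos, Cs2CO3, THF/H2O, 85 °C) should give 5-methoxy-2,2-dimethyl-6-vinylchroman F3. Anti-Markovnikov hydroboration–oxidation (9-BBN, THF; then NaOH, H2O2) should give 2-(5-methoxy-2,2-dimethylchroman-6-yl)ethanol F4. Oxidation with TEMPO (cat.) and PhI(OAc)2 in MeCN/H2O takes the primary alcohol to the acid; the fallback comes back to the route at 11 and bypasses 9.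

Step 6. The electron-rich mixed anhydride enolises sluggishly and the doubly ortho-substituted aldehyde is a poor electrophile, so acetylation and self-condensation of the aldehyde partner may outrun the intermolecular condensation. The fallback makes the C–C bond intramolecularly and sets out from 11 and 12. Selective protection of the non-chelated 4-hydroxyl of 12 (MOMCl, i-Pr2NEt, CH2Cl2, 0 °C) should give 2-hydroxy-6-methoxy-4-(methoxymethoxy)benzaldehyde F5. Steglich esterification of 11 with F5 (EDC·HCl, DMAP, CH2Cl2) should give 2-formyl-3-methoxy-5-(methoxymethoxy)phenyl 2-(5-methoxy-2,2-dimethylchroman-6-yl)acetate F6. Intramolecular Knoevenagel-type aldol condensation (DBU, MeCN, 60 °C) should give 5-methoxy-7-(methoxymethoxy)-3-(5-methoxy-2,2-dimethylchroman-6-yl)-2H-chromen-2-one F7. HCl in MeOH at 50 °C removes the acetal; the fallback comes back to the route at 14 and bypasses 13.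

**Further compounds**

F1 | step 3 | (E)-4-(3-chloro-6-fluoro-2-methoxyphenyl)but-3-en-2-one | COc1c(Cl)ccc(F)c1/C=C/C(C)=O
F2 | step 3 | 4-(3-chloro-6-fluoro-2-methoxyphenyl)butan-2-one | COc1c(Cl)ccc(F)c1CCC(C)=O
F3 | step 4 | 5-methoxy-2,2-dimethyl-6-vinylchroman | COc1c(C=C)ccc2c1CCC(C)(C)O2
F4 | step 4 | 2-(5-methoxy-2,2-dimethylchroman-6-yl)ethanol | COc1c(CCO)ccc2c1CCC(C)(C)O2
F5 | step 6 | 2-hydroxy-6-methoxy-4-(methoxymethoxy)benzaldehyde | COCOc1cc(O)c(C=O)c(OC)c1
F6 | step 6 | 2-formyl-3-methoxy-5-(methoxymethoxy)phenyl 2-(5-methoxy-2,2-dimethylchroman-6-yl)acetate | COCOc1cc(OC)c(C=O)c(OC(=O)Cc2ccc3c(c2OC)CCC(C)(C)O3)c1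
F7 | step 6 | 5-methoxy-7-(methoxymethoxy)-3-(5-methoxy-2,2-dimethylchroman-6-yl)-2H-chromen-2-one | COCOc1cc(OC)c2cc(-c3ccc4c(c3OC)CCC(C)(C)O4)c(=O)oc2c1
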